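A direct plan would condense the bis-MOM aldehyde A1 with the allyl-protected acetophenone A2 to chalcone A3, rearrange A3 with a trivalent iodine reagent (PhI(OH)OTs, MeOH) to the β-keto acetal A4, unmask and cyclodehydrate this to the 2-aryl-4-hydroxybenzofuran-3-carbaldehyde A5, then prenylate C5 and remove the allyl group. Its weakest steps would be:
- The late C5 prenylation of the phenoxide of A5: an ambident phenoxide (O- against C-alkylation, double alkylation) would be alkylated next to a free aldehyde on the most valuable intermediate.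
- The oxidative 1,2-aryl shift A3 → A4: trivalent iodine and the TsOH it releases would meet an allyl ether and two acid-labile MOM ethers on a very electron-rich arene, so over-oxidation and early MOM loss would be likely.
- The protecting-group traffic: two MOM groups and one allyl group would be put on and taken off, and about half of the steps would form no bond of the skeleton.

**Retrosynthetic overview**
- The benzenoid ring A (C3a–C4–C5–C6–C7–C7a), with its contiguous 4-OH / 5-prenyl / 6-OMe / 7-H pattern, is cut into three pieces: a furan C=C bond (C7a, C3a), a diazoacetyl unit (C4 with its oxygen, C7) and the ynol ether MeO–C≡C–CH2CH=CMe2 (C6, C5).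
- One photochemical/thermal cascade forms C7–C7a (Wolff shift), C4–C5 and C6–C7 ([2+2]) and C3a–C4 (6π electrocyclization).
- Ring order: the furan ring comes first (furan-3-carbaldehyde), the aryl ring is attached at furan C2 by Negishi coupling, and ring A is built last.
- The prenyl group arrives as a substituent of the alkyne, so no phenoxide is prenylated; no oxidative rearrangement is needed; the formyl carbon is carried as one dioxolane that also directs the lithiation; the two protecting groups fall in one final operation.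

Key step: step 7

Assumption: n-BuLi metalates 2-(furan-3-yl)-1,3-dioxolane at C2, between the ring oxygen and the acetal, as oxygen-directed α-lithiations of 3-substituted furans generally do. All isolated compounds are achiral.

**Step 1**
Reactants: 1 4-bromo-3-methoxyphenol + 2 chlorotriisopropylsilane
Product: 3 (4-bromo-3-methoxyphenoxy)triisopropylsilane
Conditions: TIPSCl (1.1 equiv), imidazole (2 equiv), DMF, rt
Reagents that add atoms: chlorotriisopropylsilane CC(C)[Si](Cl)(C(C)C)C(C)C
Why: Imidazole-mediated O-silylation should give a bulky aryl silyl ether that survives organolithium, amide-base and photochemical steps and shields the arene position between the two oxygens from later ortho-lithiation.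

**Step 2**
Reactants: 4 furan-3-carbaldehyde + 5 ethane-1,2-diol
Product: 6 2-(furan-3-yl)-1,3-dioxolane
Conditions: HOCH2CH2OH (1.5 equiv), p-TsOH·H2O (cat.), benzene, reflux, Dean–Stark
Reagents that add atoms: ethane-1,2-diol OCCO
Why: Acid-catalysed acetalization with azeotropic removal of water masks the formyl group as a dioxolane that later also serves as the directing group for C2-lithiation.

**Step 3**
Reactants: 6 2-(furan-3-yl)-1,3-dioxolane + 3 (4-bromo-3-methoxyphenoxy)triisopropylsilane
Product: 9 2-{2-[2-methoxy-4-(triisopropylsilyloxy)phenyl]furan-3-yl}-1,3-dioxolane, via 2-lithiofuran acetal 7 (not isolated), via furylzinc chloride 8 (not isolated)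
Conditions: n-BuLi (1.05 equiv), THF, –78 → –20 °C; ZnCl2 (1.1 equiv), → rt; 3, Pd(OAc)2 (2 mol %), SPhos (4 mol %), THF, 50 °C
Reagents that add atoms: none
Why: Directed α-lithiation at C2 (flanked by the ring oxygen and the chelating acetal oxygen), transmetalation to zinc and Negishi cross-coupling with the electron-rich aryl bromide should join the aryl ring to furan C2 in one pot.

**Step 4**
Reactants: 9 2-{2-[2-methoxy-4-(triisopropylsilyloxy)phenyl]furan-3-yl}-1,3-dioxolane + 10 N-methoxy-N-methylacetamide
Product: 12 1-{4-(1,3-dioxolan-2-yl)-5-[2-methoxy-4-(triisopropylsilyloxy)phenyl]furan-2-yl}ethan-1-one, via 5-lithiofuran 11 (not isolated)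
Conditions: n-BuLi (1.1 equiv), THF, –78 → –30 °C; MeC(O)N(OMe)Me (1.3 equiv), –78 °C → rt; H2O
Reagents that add atoms: N-methoxy-N-methylacetamide CON(C)C(C)=O
Why: The only remaining furan α-position (C5) should be lithiated, and Weinreb acylation through the stable chelated tetrahedral intermediate should stop at the methyl ketone.

**Step 5**
Reactants: 12 the methyl ketone + 13 2,2,2-trifluoroethyl trifluoroacetate + 14 methanesulfonyl azide
Product: 16 2-diazo-1-{4-(1,3-dioxolan-2-yl)-5-[2-methoxy-4-(triisopropylsilyloxy)phenyl]furan-2-yl}ethan-1-one, via trifluoroacetyl ketone 15 (not isolated)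
Conditions: LiN(SiMe3)2 (1.1 equiv), THF, –78 °C; CF3CO2CH2CF3 (1.2 equiv), –78 °C; AcOH (1.2 equiv) quench; then MsN3 (1.5 equiv), Et3N (1.5 equiv), H2O (1 equiv), MeCN, rt
Reagents that add atoms: methanesulfonyl azide CS(=O)(=O)N=[N+]=[N-]
Why: In this detrifluoroacetylative diazo transfer, Claisen trifluoroacetylation activates the methyl ketone for Regitz diazo transfer and the trifluoroacetyl group is then cleaved; every stage is basic or near-neutral, so the dioxolane and silyl ether should remain.

**Step 6**
Reactants: 17 2-chloro-1,1-dimethoxyethane + 18 1-bromo-3-methylbut-2-ene (prenyl bromide)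
Product: 20 1-methoxy-5-methylhex-4-en-1-yne, via sodium methoxyacetylide 19 (not isolated)
Conditions: NaNH2 (3.1 equiv), liq. NH3, –33 °C; prenyl bromide (1.3 equiv), –33 °C; NH3 evaporated, pentane/H2O, distillation
Reagents that add atoms: 1-bromo-3-methylbut-2-ene CC(C)=CCBr
Why: Twofold elimination (HCl, then MeOH) from the chloroacetal by sodium amide should give sodium methoxyacetylide, which is C-alkylated by SN2 substitution at the primary carbon of the allylic bromide.

**Step 7**
Reactants: 16 the furyl diazomethyl ketone + 20 1-methoxy-5-methylhex-4-en-1-yne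
Product: 25 3-(1,3-dioxolan-2-yl)-6-methoxy-2-[2-methoxy-4-(triisopropylsilyloxy)phenyl]-5-(3-methylbut-2-en-1-yl)-1-benzofuran-4-ol, via furylketene 21 (not isolated), via cyclobutenone 22 (not isolated), via dienylketene 23 (not isolated), via cyclohexadienone 24 (not isolated)
Conditions: 20 (2 equiv), degassed ClCH2CH2Cl (0.05 M), hν (254 nm, low-pressure Hg lamps, Vycor), rt; then 80 °C, 3–5 h
Reagents that add atoms: none
Why: Photochemical Wolff rearrangement of 16 (loss of N2, 1,2-shift of the furyl group) should give furylketene 21, which is captured in a regioselective [2+2] cycloaddition by ynol ether 20 (its prenyl-bearing carbon bonds to the ketene carbonyl carbon) to give cyclobutenone 22; on heating, reversible 4π electrocyclic ring opening gives dienylketene 23, thermal 6π electrocyclization onto furan C3 gives cyclohexadienone 24, and enolization aromatizes ring A. The closest known reaction type is the Danheiser benzannulation in its diazo ketone form, which has been run with aryl and heteroaryl diazomethyl ketones and alkoxy- or siloxyalkynes. Ring A (C3a–C4–C5–C6–C7–C7a) is closed as a six-membered carbocycle by the disrotatory 6π electrocyclization (bond C3a–C4), after C4–C5 and C6–C7 were made in the [2+2] step and C7–C7a in the Wolff shift. No stereocenter remains, since the sp3 carbons of 22 and 24 are transient and racemic. The step needs one regiochemical outcome, OH/prenyl/OMe/H in this order around C4–C7, which the polarization of the ynol ether secures; ring closure can only reach furan C3, because the other neighbour of the ketene-bearing carbon is the ring oxygen. A twofold excess of 20 should keep the product phenol from intercepting ketene 21.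

**Step 8**
Reactants: 25 the silyl-protected benzofuran acetal + 26 water
Product: 28 4-hydroxy-2-(4-hydroxy-2-methoxyphenyl)-6-methoxy-5-(3-methylbut-2-en-1-yl)-1-benzofuran-3-carbaldehyde (the target), via desilylated acetal 27 (not isolated)
Conditions: TBAF (1.1 equiv), THF, 0 °C; then 1 M aq. HCl, THF, rt, short contact
Reagents that add atoms: water O
Why: Fluoride-induced desilylation followed by specific-acid-catalysed hydrolysis of the dioxolane (its oxocarbenium ion is stabilized by the electron-rich benzofuran) should free the phenol and the aldehyde under conditions too mild to cyclize the ortho-prenylphenol to a chroman.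

**Compound list**
1 | 4-bromo-3-methoxyphenol | COc1cc(O)ccc1Br | starting material
2 | chlorotriisopropylsilane | CC(C)[Si](Cl)(C(C)C)C(C)C | starting material
3 | (4-bromo-3-methoxyphenoxy)triisopropylsilane | COc1cc(O[Si](C(C)C)(C(C)C)C(C)C)ccc1Br | intermediate
4 | furan-3-carbaldehyde | O=Cc1ccoc1 | starting material
5 | ethane-1,2-diol | OCCO | starting material
6 | 2-(furan-3-yl)-1,3-dioxolane | c1cc(C2OCCO2)co1 | intermediate
7 | [3-(1,3-dioxolan-2-yl)furan-2-yl]lithium, formed in situ | [Li]c1occc1C1OCCO1 | intermediate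
8 | chloro[3-(1,3-dioxolan-2-yl)furan-2-yl]zinc, formed in situ | Cl[Zn]c1occc1C1OCCO1 | intermediate
9 | 2-{2-[2-methoxy-4-(triisopropylsilyloxy)phenyl]furan-3-yl}-1,3-dioxolane | COc1cc(O[Si](C(C)C)(C(C)C)C(C)C)ccc1-c1occc1C1OCCO1 | intermediate
10 | N-methoxy-N-methylacetamide | CON(C)C(C)=O | starting material
11 | {4-(1,3-dioxolan-2-yl)-5-[2-methoxy-4-(triisopropylsilyloxy)phenyl]furan-2-yl}lithium, formed in situ | COc1cc(O[Si](C(C)C)(C(C)C)C(C)C)ccc1-c1oc([Li])cc1C1OCCO1 | intermediate
12 | 1-{4-(1,3-dioxolan-2-yl)-5-[2-methoxy-4-(triisopropylsilyloxy)phenyl]furan-2-yl}ethan-1-one | COc1cc(O[Si](C(C)C)(C(C)C)C(C)C)ccc1-c1oc(C(C)=O)cc1C1OCCO1 | intermediate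
13 | 2,2,2-trifluoroethyl trifluoroacetate | O=C(OCC(F)(F)F)C(F)(F)F | starting material
14 | methanesulfonyl azide | CS(=O)(=O)N=[N+]=[N-] | starting material
15 | 1-{4-(1,3-dioxolan-2-yl)-5-[2-methoxy-4-(triisopropylsilyloxy)phenyl]furan-2-yl}-4,4,4-trifluorobutane-1,3-dione, formed in situ | COc1cc(O[Si](C(C)C)(C(C)C)C(C)C)ccc1-c1oc(C(=O)CC(=O)C(F)(F)F)cc1C1OCCO1 | intermediate
16 | 2-diazo-1-{4-(1,3-dioxolan-2-yl)-5-[2-methoxy-4-(triisopropylsilyloxy)phenyl]furan-2-yl}ethan-1-one | COc1cc(O[Si](C(C)C)(C(C)C)C(C)C)ccc1-c1oc(C(=O)C=[N+]=[N-])cc1C1OCCO1 | intermediate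
17 | 2-chloro-1,1-dimethoxyethane | COC(CCl)OC | starting material
18 | 1-bromo-3-methylbut-2-ene (prenyl bromide) | CC(C)=CCBr | starting material
19 | sodium methoxyacetylide, formed in situ | COC#C[Na] | intermediate
20 | 1-methoxy-5-methylhex-4-en-1-yne | COC#CCC=C(C)C | intermediate
21 | 2-{4-(1,3-dioxolan-2-yl)-5-[2-methoxy-4-(triisopropylsilyloxy)phenyl]furan-2-yl}ethen-1-one (furylketene), formed in situ | COc1cc(O[Si](C(C)C)(C(C)C)C(C)C)ccc1-c1oc(C=C=O)cc1C1OCCO1 | intermediate
22 | 4-{4-(1,3-dioxolan-2-yl)-5-[2-methoxy-4-(triisopropylsilyloxy)phenyl]furan-2-yl}-3-methoxy-2-(3-methylbut-2-en-1-yl)cyclobut-2-en-1-one, racemic, formed in situ | COc1cc(O[Si](C(C)C)(C(C)C)C(C)C)ccc1-c1oc(C2C(=O)C(CC=C(C)C)=C2OC)cc1C1OCCO1 | intermediate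
23 | (3E)-4-{4-(1,3-dioxolan-2-yl)-5-[2-methoxy-4-(triisopropylsilyloxy)phenyl]furan-2-yl}-3-methoxy-2-(3-methylbut-2-en-1-yl)buta-1,3-dien-1-one (dienylketene, furyl cis to the ketenyl carbon), formed in situ | COc1cc(O[Si](C(C)C)(C(C)C)C(C)C)ccc1-c1oc(/C=C(OC)\C(CC=C(C)C)=C=O)cc1C1OCCO1 | intermediate
24 | 3-(1,3-dioxolan-2-yl)-6-methoxy-2-[2-methoxy-4-(triisopropylsilyloxy)phenyl]-5-(3-methylbut-2-en-1-yl)-3aH-1-benzofuran-4-one, racemic, formed in situ | O=C1C(CC=C(C)C)=C(OC)C=C2OC(c3ccc(O[Si](C(C)C)(C(C)C)C(C)C)cc3OC)=C(C3OCCO3)C12 | intermediate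
25 | 3-(1,3-dioxolan-2-yl)-6-methoxy-2-[2-methoxy-4-(triisopropylsilyloxy)phenyl]-5-(3-methylbut-2-en-1-yl)-1-benzofuran-4-ol | COc1cc2oc(-c3ccc(O[Si](C(C)C)(C(C)C)C(C)C)cc3OC)c(C3OCCO3)c2c(O)c1CC=C(C)C | intermediate
26 | water | O | starting material
27 | 3-(1,3-dioxolan-2-yl)-2-(4-hydroxy-2-methoxyphenyl)-6-methoxy-5-(3-methylbut-2-en-1-yl)-1-benzofuran-4-ol, formed in situ | COc1cc(O)ccc1-c1oc2cc(OC)c(CC=C(C)C)c(O)c2c1C1OCCO1 | intermediate
28 | 4-hydroxy-2-(4-hydroxy-2-methoxyphenyl)-6-methoxy-5-(3-methylbut-2-en-1-yl)-1-benzofuran-3-carbaldehyde (achiral) | COc1cc(O)ccc1-c1oc2cc(OC)c(CC=C(C)C)c(O)c2c1C=O | target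

**Step count and risks**
Total step count: 8. Longest linear sequence: 6 steps (steps 2, 3, 4, 5, 7, 8, from furan-3-carbaldehyde).

Steps most likely to fail:

1. Step 7. The cascade may suffer from secondary photochemistry of the arylfuran chromophore or of cyclobutenone 22 under 254 nm light, or from interception of ketene 21 by the phenol that is being formed. Fallback, setting out from 16 and coming back at 25: the ketene would be generated in the dark. Wolff rearrangement of 16 catalysed by AgO2CPh/Et3N in THF/H2O would give 2-{4-(1,3-dioxolan-2-yl)-5-[2-methoxy-4-(triisopropylsilyloxy)phenyl]furan-2-yl}acetic acid F4. 1-Chloro-N,N,2-trimethylprop-1-en-1-amine in CH2Cl2 would convert it under neutral conditions to the acid chloride F5. Slow addition of Et3N to F5 and alkyne 20 in toluene at rt would form ketene 21 by dehydrochlorination and trap it as cyclobutenone 22. Heating at 80–110 °C would then carry 22 through 23 and 24 to 25 with no light present.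

2. Step 3. Lithiation of 6 may be divided between C2 and C5, or the furylzinc reagent may couple sluggishly with the electron-rich, ortho-substituted bromide. Fallback, setting out from 3 and coming back at 9: the biaryl bond would be made by C–H activation at the ester oxidation level. Direct C2-arylation of ethyl furan-3-carboxylate with 3 (Pd(PPh3)4, KOAc, toluene, 110 °C) would give ethyl 2-[2-methoxy-4-(triisopropylsilyloxy)phenyl]furan-3-carboxylate F1. Reduction with i-Bu2AlH (CH2Cl2, –78 °C) would give {2-[2-methoxy-4-(triisopropylsilyloxy)phenyl]furan-3-yl}methanol F2. Oxidation with MnO2 (CH2Cl2, rt) would give 2-[2-methoxy-4-(triisopropylsilyloxy)phenyl]furan-3-carbaldehyde F3, and acetalization with 5 (p-TsOH cat., benzene, Dean–Stark) would return to 9.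

3. Step 4. Deprotonation of 9 may compete on the aryl ring (ortho to the methoxy group) or at the acetal C–H, which would give misplaced acylation or fragmentation of the dioxolane. Fallback, setting out from 9 and coming back at 12: the acetyl group would be introduced by electrophilic substitution and cross-coupling. NBS in DMF at –40 °C would brominate the furan α-position to give 2-{5-bromo-2-[2-methoxy-4-(triisopropylsilyloxy)phenyl]furan-3-yl}-1,3-dioxolane F6. Stille coupling with tributyl(1-ethoxyethenyl)stannane (Pd(PPh3)4, toluene, 90 °C) would give 2-{5-(1-ethoxyethenyl)-2-[2-methoxy-4-(triisopropylsilyloxy)phenyl]furan-3-yl}-1,3-dioxolane F7. Brief treatment with dilute oxalic acid in wet THF at 0 °C would hydrolyse the enol ether, far faster than the dioxolane, to ketone 12.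

**Further compounds**
F1 | step 3 | ethyl 2-[2-methoxy-4-(triisopropylsilyloxy)phenyl]furan-3-carboxylate | CCOC(=O)c1ccoc1-c1ccc(O[Si](C(C)C)(C(C)C)C(C)C)cc1OC
F2 | step 3 | {2-[2-methoxy-4-(triisopropylsilyloxy)phenyl]furan-3-yl}methanol | OCc1ccoc1-c1ccc(O[Si](C(C)C)(C(C)C)C(C)C)cc1OC
F3 | step 3 | 2-[2-methoxy-4-(triisopropylsilyloxy)phenyl]furan-3-carbaldehyde | O=Cc1ccoc1-c1ccc(O[Si](C(C)C)(C(C)C)C(C)C)cc1OC
F4 | step 7 | 2-{4-(1,3-dioxolan-2-yl)-5-[2-methoxy-4-(triisopropylsilyloxy)phenyl]furan-2-yl}acetic acid | COc1cc(O[Si](C(C)C)(C(C)C)C(C)C)ccc1-c1oc(CC(=O)O)cc1C1OCCO1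
F5 | step 7 | 2-{4-(1,3-dioxolan-2-yl)-5-[2-methoxy-4-(triisopropylsilyloxy)phenyl]furan-2-yl}acetyl chloride | COc1cc(O[Si](C(C)C)(C(C)C)C(C)C)ccc1-c1oc(CC(=O)Cl)cc1C1OCCO1
F6 | step 4 | 2-{5-bromo-2-[2-methoxy-4-(triisopropylsilyloxy)phenyl]furan-3-yl}-1,3-dioxolane | COc1cc(O[Si](C(C)C)(C(C)C)C(C)C)ccc1-c1oc(Br)cc1C1OCCO1
F7 | step 4 | 2-{5-(1-ethoxyethenyl)-2-[2-methoxy-4-(triisopropylsilyloxy)phenyl]furan-3-yl}-1,3-dioxolane | COc1cc(O[Si](C(C)C)(C(C)C)C(C)C)ccc1-c1oc(C(=C)OCC)cc1C1OCCO1
A1 | direct plan | 4-methoxy-2,6-bis(methoxymethoxy)benzaldehyde | COCOc1cc(OC)cc(OCOC)c1C=O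
A2 | direct plan | 1-[4-(allyloxy)-2-methoxyphenyl]ethan-1-one | CC(=O)c1ccc(OCC=C)cc1OC
A3 | direct plan | (E)-1-[4-(allyloxy)-2-methoxyphenyl]-3-[4-methoxy-2,6-bis(methoxymethoxy)phenyl]prop-2-en-1-one | COCOc1cc(OC)cc(OCOC)c1/C=C/C(=O)c1ccc(OCC=C)cc1OC
A4 | direct plan | 1-[4-(allyloxy)-2-methoxyphenyl]-3,3-dimethoxy-2-[4-methoxy-2,6-bis(methoxymethoxy)phenyl]propan-1-one (racemic) | COC(OC)C(C(=O)c1ccc(OCC=C)cc1OC)c1c(OCOC)cc(OC)cc1OCOC
A5 | direct plan | 2-[4-(allyloxy)-2-methoxyphenyl]-4-hydroxy-6-methoxy-1-benzofuran-3-carbaldehyde | COc1cc(O)c2c(C=O)c(-c3ccc(OCC=C)cc3OC)oc2c1
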